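# Proposed total synthesis of vismiaphenone D

## Analysis of the target

Vismiaphenone D (13, C24H28O5) is a benzophenone in which a hexasubstituted ring A and a 4-hydroxyphenyl ring B are joined through the ketone carbon C7. In ring A, C1 carries the aroyl group, C2 and C6 carry hydroxy groups that chelate the ketone, C3 and C5 carry prenyl groups, and C4 carries the only methyl ether. A local mirror plane therefore runs through C7, C1 and C4. There is no stereocentre, and each side-chain alkene ends in two identical methyl groups, so no configuration has to be set.

The sensitive groups are the two prenyl chains and ring A itself. Each prenyl chain lies ortho to a free phenol, so Brønsted or Lewis acids close it to a 2,2-dimethylchroman and hydrogenation saturates it. Ring A is very electron-rich and is easily oxidised as its phenoxide.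

The difficulty is selectivity, not size. No position of ring A is free. Four oxygen atoms of similar acidity must be told apart so that only O4, wedged between two prenyl groups, is methylated. The C–C bonds to C3 and C5 would have to be made on an ambident phenoxide that also offers O-alkylation and geminal, dearomatising alkylation.

The route exploits one feature. Oxygen sits on C7, C6, C4 and C2, that is on every second carbon of the chain C7–C1–C6–C5–C4–C3–C2. Ring A plus C7 is thus a folded tetra-β-carbonyl chain, its former methylene carbons are C1, C3 and C5, and the two prenyl groups sit on C3 and C5. If ring A is made from this chain, every substituent can be placed on an sp3 or enol carbon before the ring exists.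

## Retrosynthetic reasoning

**Ring bond C1–C2 of 13.** Cutting this bond (equivalent by symmetry to C1–C6) unfolds ring A into keto ester 12. In 12, C1 is the CH2 of a β-diketone and C2 is an ester carbonyl. This is the only ring bond whose formation is a Claisen condensation between the most acidic carbon and the only ester of the chain. The gain is that a hexasubstituted arene becomes an open chain with ordinary enolate positions. Compound 12 need not be made as such, because its cyclic enol lactone is the 2-pyrone 11, which apart from the silyl group is an isomer of 13. Pyrone atoms C2 to C6 already carry the substituents of ring A atoms C2 to C6. The forward reaction only has to exchange the ring oxygen O1 for the exocyclic carbon C1 by alkoxide ring opening and Claisen reclosure.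

**Bond C1–C7.** Compound 11 is cut between the side-chain CH2 and the aryl ketone into the 6-methyl-2-pyrone 8 and the non-enolisable aryl ester 10. The methyl group of 8 is the only position whose anion is conjugated with the lactone carbonyl, so the bond is made by a vinylogous Claisen acylation. The enolate of 11 formed in that acylation is exactly what the ring transformation needs. Both cuts are therefore carried out in one flask, and the key step starts from two much simpler compounds, 8 and 10. One carbon, the methyl carbon of 8, receives both new C–C bonds and becomes C1.

**Bond O4–CH3.** Compound 8 goes back to the 4-hydroxy-2-pyrone 7. At this stage the molecule holds a single hydroxy group. The problem of picking one oxygen out of four in 13 shrinks to the O-alkylation of one vinylogous acid.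

**Lactone bond O1–C2 and chain bond C5–C6.** Compound 7 is the enol lactone of the 3,5-dioxo ester 6. Compound 6 is cut next to the terminal acetyl group into the β-keto ester 4 (as its dianion) and the acetyl donor 5. Compound 5 supplies C6 and the carbon that ends as C1. The forward reaction must acylate the γ-carbon of 4 without proton transfer from the more acidic product, which is why an amide that gives a stable tetrahedral adduct is chosen.

**The two prenyl bonds at C3 and C5.** Compound 4 is cut into 1 and two equivalents of 2. The γ-carbon of 1 becomes C5 and its α-carbon becomes C3. Both C–C bonds are made by SN2 alkylation of sp3 carbons, ordered by the different basicity of the two anionic sites. O-prenylation and dearomatising geminal prenylation of a phenoxide cannot arise.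

**Silyl ether of ring B.** Compound 10 comes from 9. The silyl group is chosen because it survives the amide base at low temperature and is lost in the alkoxide medium of the key step. No deprotection step is spent, and no acid or hydrogenation ever meets the prenyl groups.

## Alternatives that were turned down

**Alternative 1:** the textbook route.

- *Disconnection:* ring A is bought as phloroglucinol A1. The cuts are C1–C7, then the two prenyl bonds, then O4–CH3.
- *Forward:* Friedel–Crafts or Hoesch aroylation of A1 with an aroyl donor derived from 9 gives tetrahydroxybenzophenone A2. The key step is the double C-prenylation of A2 with 2 under base to the diprenyl compound A3. Mono-O-methylation follows.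
- *Why turned down:* the polyphenoxide of A2 is nucleophilic at O2/O6, O4, O4′ and C3/C5. Each C-prenylation makes the ring more electron-rich, so a third, geminal alkylation with dearomatisation competes with the second. In A3 the oxygen to be methylated (O4) is the most hindered one. O4′ is unhindered and of like acidity, since both lie para to the ketone, so ring B needs a protecting group that must later leave without acid or hydrogenolysis. The count rises to five or six steps, none of them builds skeleton, and every selectivity problem is left to separation.

**Alternative 2:** Danheiser benzannulation.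

- *Disconnection:* ring A is cut into a four-carbon and a two-carbon piece.
- *Forward:* 3-methoxy-2,4-diprenylcyclobutenone A4 opens thermally to a vinylketene. This adds to the siloxy ynone A5 by (2+2) cycloaddition, and 4π opening followed by 6π closure gives the fully substituted phenol A6.
- *Why turned down:* the atom mapping fits the target exactly, but the alkyne carbon that must attack the ketene carbonyl also carries the aroyl group. The push-pull alkyne A5 is thus a poor ketenophile, and it is also hard to make and to keep. With an alkyne that lacks the aroyl group, C1 would remain C–H and the aroyl group would have to be added by electrophilic acylation to an acid-sensitive ring. A4 itself costs about three steps (ketene dimerisation, isomerisation, O-methylation), and a silyl group would still have to be removed at the end.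

**Alternative 3:** a (5+1) double Claisen annulation.

- *Disconnection:* both bonds at C1 (C1–C2 and C1–C6) are cut, giving the symmetric C5 diester A7 and the methyl ketone A8.
- *Forward:* the enolate of A8 would be acylated twice by A7 and the product would aromatise. On paper this is the shortest route.
- *Why turned down:* the C–H of A7 between the ester and the enol ether is a vinylogous malonate proton, several pK units more acidic than the methyl ketone. Proton transfer would quench the nucleophile and turn the electrophile into an inert dienolate. The two carbonyl groups left for the slow intermolecular attack are an α-branched ester and a vinylogous carbonate, and self-condensation of A8 would use the waiting time. The chosen route keeps the same ring-closing bond but makes it intramolecular, and it buys the C1–C6 bond with the acetyl unit.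

Key step: step 5

Remark on the chemistry: compounds 3, 6, 11 and 12 exist in the flask as metal enolates or chelates and are named and drawn in their neutral forms. The ring A numbering (C1 to C7) is used for the same atoms in 8, 11 and 12, where it coincides with the pyrone numbering for C2 to C6.

## Route

Step 1
Reactants: 1 methyl acetoacetate; 2 prenyl bromide (1-bromo-3-methylbut-2-ene, two equivalents)
Product: 4 methyl 7-methyl-2-(3-methylbut-2-en-1-yl)-3-oxooct-6-enoate, via methyl 7-methyl-3-oxooct-6-enoate 3 (not isolated)
Conditions: NaH (1.1 equiv), THF, 0 °C; n-BuLi (1.05 equiv), 0 °C; 2 (1.0 equiv), 0 °C; then 2 (1.1 equiv), 0 °C → reflux; aq. NH4Cl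
Reagents that add atoms: none
Why: Sequential γ- then α-alkylation of the acetoacetate dianion: the more basic terminal carbanion reacts first with the allylic bromide (SN2) to give the enolate of 3, which the second equivalent alkylates at its central carbon on warming. Both prenyl C–C bonds (future C5 and C3) are thus made on sp3 carbons, and the new stereocentre is racemic and is erased in step 2.

Step 2
Reactants: 4 methyl 7-methyl-2-(3-methylbut-2-en-1-yl)-3-oxooct-6-enoate; 5 N-methoxy-N-methylacetamide
Product: 7 4-hydroxy-6-methyl-3,5-bis(3-methylbut-2-en-1-yl)-2H-pyran-2-one, via 3,5-dioxo ester 6 (not isolated)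
Conditions: LiN(i-Pr)2 (LDA, 2.2 equiv), THF, −78 → 0 °C; 5 (1.1 equiv), −78 → 0 °C; aq. NH4Cl; crude 6 in toluene, DBU (1.5 equiv), 80 °C; cold aq. citric acid
Reagents that add atoms: none
Why: The dianion of the 2-substituted β-keto ester is acylated at its γ-carbon by the N-methoxy-N-methyl amide (Weinreb ketone synthesis), whose chelated tetrahedral adduct blocks over-addition and proton transfer from the product. DBU-promoted enol lactonisation of 6 with loss of methanol is the standard entry to 3,5-dialkyl-4-hydroxy-2-pyrones, and both stereocentres of 6 vanish in the planar ring.

Step 3
Reactants: 7 4-hydroxy-6-methyl-3,5-bis(3-methylbut-2-en-1-yl)-2H-pyran-2-one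
Product: 8 4-methoxy-6-methyl-3,5-bis(3-methylbut-2-en-1-yl)-2H-pyran-2-one
Conditions: Me2SO4 (1.1 equiv), K2CO3 (1.5 equiv), acetone, reflux
Reagents that add atoms: dimethyl sulfate, COS(=O)(=O)OC
Why: O-Alkylation of a vinylogous carboxylic acid with a hard methylating agent, under the conditions that turn 4-hydroxy-6-methyl-2-pyrone into its 4-methyl ether. Compound 7 has a single OH, so the methyl group that ends on O4 of ring A is placed without any competing phenol, and C-methylation at C3 would cost the pyrone conjugation.

Step 4
Reactants: 9 methyl 4-hydroxybenzoate
Product: 10 methyl 4-[(tert-butyldimethylsilyl)oxy]benzoate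
Conditions: TBSCl (1.1 equiv), imidazole (2.2 equiv), DMF, rt
Reagents that add atoms: tert-butyldimethylsilyl chloride, CC(C)(C)[Si](C)(C)Cl
Why: Standard silylation of a phenol, which keeps the ester electrophilic by preventing formation of a deactivating phenoxide. The aryl silyl ether stands LDA at −78 °C and is cleaved by methoxide in step 5.

Step 5
Reactants: 8 4-methoxy-6-methyl-3,5-bis(3-methylbut-2-en-1-yl)-2H-pyran-2-one; 10 methyl 4-[(tert-butyldimethylsilyl)oxy]benzoate
Product: 13 vismiaphenone D, via silylated 6-phenacylpyrone 11 (not isolated), via ring-opened keto ester 12 (not isolated)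
Conditions: LiN(i-Pr)2 (LDA, 2.2 equiv), THF, −78 °C; 10 (1.05 equiv), −78 → 0 °C; then Mg(OMe)2 (4 equiv) in MeOH, argon, THF distilled off, reflux; cold 1 M HCl to pH 4
Reagents that add atoms: magnesium dimethoxide, C[O-].C[O-].[Mg+2] (its methoxide is held only by intermediate 12 and leaves again on ring closure)
Why: LDA deprotonates 8 only at the C6-methyl group, the one position whose anion is conjugated through C5=C6 and C3=C4 with the lactone carbonyl (C3 and C5 carry no ring hydrogen); the anion attacks the non-enolisable ester 10 through its exocyclic carbon in a vinylogous crossed Claisen condensation, and the second equivalent of base stores 11 as its enolate. In hot methanolic Mg(OMe)2 the aryl silyl ether is cleaved, methoxide adds to the lactone carbonyl C2, and acyl–oxygen fission opens the ring to the magnesium chelate of 12, whose C3=C4 enol ether inherits from the ring the geometry that holds the ester and the β-diketone arm on the same side. The doubly activated carbon C1 then attacks the ester carbonyl C2 in a 6-(enolexo)-exo-trig Claisen (Dieckmann-type) closure of the six-membered carbocycle, methoxide leaves, and enolisation gives the arene, so that the ring oxygen O1 has been exchanged for the former methyl carbon. The closest known reaction types are the lateral acylation of 4-methoxy-6-methyl-2-pyrone and the base-induced conversion of 6-(2-oxoalkyl)-4-hydroxy- and -4-methoxy-2-pyrones, and of the 3,5,7-trioxo esters behind them, into acylphloroglucinols. No stereocentre is formed, and the one stereocentre of 12 (C5) is lost on aromatisation. The step needs Claisen rather than aldol folding: the aldol mode would require the prenyl-bearing carbon C3, locked in the enol ether, to attack C7 and would end in a quaternary carbon that cannot aromatise, while relactonisation is reversible and methoxide attack at C4 is degenerate, so only the Claisen path has an irreversible exit, the chelated magnesium phenoxide of 13. The substitution pattern is secured by the substrate: pyrone atoms C2 to C6 become ring A atoms C2 to C6 with their substituents, O4 is already methylated, and the two new phenol oxygens are the lactone carbonyl oxygen (on C2) and O1 (on C6).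

## Compound list

1 | methyl acetoacetate | COC(=O)CC(C)=O | starting material
2 | prenyl bromide (1-bromo-3-methylbut-2-ene) | CC(C)=CCBr | starting material
3 | methyl 7-methyl-3-oxooct-6-enoate (in the flask as its enolate) | COC(=O)CC(=O)CCC=C(C)C | intermediate
4 | methyl 7-methyl-2-(3-methylbut-2-en-1-yl)-3-oxooct-6-enoate (racemic) | COC(=O)C(CC=C(C)C)C(=O)CCC=C(C)C | intermediate
5 | N-methoxy-N-methylacetamide | CON(C)C(C)=O | starting material
6 | methyl 4-acetyl-7-methyl-2-(3-methylbut-2-en-1-yl)-3-oxooct-6-enoate (3,5-dioxo ester, mixture of diastereomers and enol forms) | COC(=O)C(CC=C(C)C)C(=O)C(CC=C(C)C)C(C)=O | intermediate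
7 | 4-hydroxy-6-methyl-3,5-bis(3-methylbut-2-en-1-yl)-2H-pyran-2-one | CC1=C(CC=C(C)C)C(O)=C(CC=C(C)C)C(=O)O1 | intermediate
8 | 4-methoxy-6-methyl-3,5-bis(3-methylbut-2-en-1-yl)-2H-pyran-2-one | CC1=C(CC=C(C)C)C(OC)=C(CC=C(C)C)C(=O)O1 | intermediate
9 | methyl 4-hydroxybenzoate | COC(=O)c1ccc(O)cc1 | starting material
10 | methyl 4-[(tert-butyldimethylsilyl)oxy]benzoate | COC(=O)c1ccc(O[Si](C)(C)C(C)(C)C)cc1 | intermediate
11 | 6-{2-[4-(tert-butyldimethylsilyloxy)phenyl]-2-oxoethyl}-4-methoxy-3,5-bis(3-methylbut-2-en-1-yl)-2H-pyran-2-one (in the flask as its lithium enolate) | COC1=C(CC=C(C)C)C(=O)OC(CC(=O)c2ccc(O[Si](C)(C)C(C)(C)C)cc2)=C1CC=C(C)C | intermediate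
12 | methyl (2E)-7-(4-hydroxyphenyl)-3-methoxy-2,4-bis(3-methylbut-2-en-1-yl)-5,7-dioxohept-2-enoate (racemic, in the flask as its magnesium chelate) | COC(=O)/C(CC=C(C)C)=C(OC)\C(CC=C(C)C)C(=O)CC(=O)c1ccc(O)cc1 | intermediate
13 | vismiaphenone D, [2,6-dihydroxy-4-methoxy-3,5-bis(3-methylbut-2-en-1-yl)phenyl](4-hydroxyphenyl)methanone | COc1c(CC=C(C)C)c(O)c(C(=O)c2ccc(O)cc2)c(O)c1CC=C(C)C | target

## Step count and risk

Total step count: 5. Longest linear sequence: 4 (steps 1, 2, 3 and 5). Step 4 is a one-step branch.

**Step 5 (key step).**

- *Most likely failure:* slow opening of the lactone. Compound 11 is present as a delocalised enolate (a dianion after desilylation), and C2 is flanked by the C3-prenyl group.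
- *What may happen instead:* methoxide may attack C7 and cleave the β-diketone, a retro-Claisen loss of the aroyl group. The enolate oxygen on C7 may displace the C4 methoxy group by addition–elimination, closing a γ-pyrone. In the first stage, proton transfer from the product to the pyrone anion may leave the acylation incomplete.
- *Fallback:* it sets out from 8, comes back at 13, and attaches the aroyl group only after the ring has been transformed. Compound 8, which stays neutral and so more electrophilic in methoxide, is heated alone with NaOMe in MeOH in a sealed vessel (about 150–180 °C). Ring opening and Dieckmann-type closure of the methyl ketone onto the ester should give 5-methoxy-4,6-bis(3-methylbut-2-en-1-yl)benzene-1,3-diol F1. MOMCl and i-Pr2NEt protect both phenols to give 2-methoxy-4,6-bis(methoxymethoxy)-1,3-bis(3-methylbut-2-en-1-yl)benzene F2. n-BuLi in THF at 0 °C removes the only aromatic hydrogen, which lies between the two acetal oxygens (directed ortho metalation). The aryllithium is acylated with 10 to give the hindered ketone {4-[(tert-butyldimethylsilyl)oxy]phenyl}[4-methoxy-2,6-bis(methoxymethoxy)-3,5-bis(3-methylbut-2-en-1-yl)phenyl]methanone F3. Bu4NF frees ring B to give (4-hydroxyphenyl)[4-methoxy-2,6-bis(methoxymethoxy)-3,5-bis(3-methylbut-2-en-1-yl)phenyl]methanone F4. Dilute methanolic HCl at room temperature then removes the two acetals to give 13.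

**Step 2.**

- *Most likely failure:* proton transfer instead of acylation, because the γ-carbanion is basic enough to enolise the acetyl donor 5. The second deprotonation of the α-branched β-keto ester may also be incomplete.
- *Fallback:* it sets out from 4, comes back at 6, and replaces the acylation by an aldol addition plus oxidation. The dianion of 4 adds to acetaldehyde at −78 °C to give methyl 4-(1-hydroxyethyl)-7-methyl-2-(3-methylbut-2-en-1-yl)-3-oxooct-6-enoate F5. Dess–Martin periodinane oxidises it to 6, which is lactonised with DBU as before.

**Step 3.**

- *Most likely failure:* the pyrone anion is ambident. Methylation on the lactone carbonyl oxygen (formation of the 2-methoxy-4-pyrone isomer) would later deliver a free O4. The two flanking prenyl groups slow attack at O4.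
- *Fallback:* it sets out from 7, comes back at 8, and forms the C4–O bond instead of the O–CH3 bond. TsCl and Et3N convert 7 into 6-methyl-3,5-bis(3-methylbut-2-en-1-yl)-2-oxo-2H-pyran-4-yl 4-methylbenzenesulfonate F6. NaOMe (1 equiv) in MeOH at 0 °C replaces the sulfonate by addition–elimination at C4, which fixes the methoxy group on C4 of an intact 2-pyrone.

**Step 1.**

- *Most likely failure:* loss of control in the second alkylation. Proton exchange between product and enolate would lead to geminal α,α-dialkylation beside unreacted monoalkylated material, and some O-alkylation may occur.
- *Fallback:* it sets out from 2, comes back at 4, and replaces the double alkylation by a dimerisation. Compound 2 alkylates the lithium enolate of methyl acetate (LDA, THF, −78 °C) to give methyl 5-methylhex-4-enoate F7. Claisen self-condensation of F7 (NaH, catalytic MeOH, THF, reflux) gives 4, with one prenyl group delivered by each ester molecule.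

## Further compounds

F1 | step 5 | 5-methoxy-4,6-bis(3-methylbut-2-en-1-yl)benzene-1,3-diol | COc1c(CC=C(C)C)c(O)cc(O)c1CC=C(C)C
F2 | step 5 | 2-methoxy-4,6-bis(methoxymethoxy)-1,3-bis(3-methylbut-2-en-1-yl)benzene | COCOc1cc(OCOC)c(CC=C(C)C)c(OC)c1CC=C(C)C
F3 | step 5 | {4-[(tert-butyldimethylsilyl)oxy]phenyl}[4-methoxy-2,6-bis(methoxymethoxy)-3,5-bis(3-methylbut-2-en-1-yl)phenyl]methanone | COCOc1c(C(=O)c2ccc(O[Si](C)(C)C(C)(C)C)cc2)c(OCOC)c(CC=C(C)C)c(OC)c1CC=C(C)C
F4 | step 5 | (4-hydroxyphenyl)[4-methoxy-2,6-bis(methoxymethoxy)-3,5-bis(3-methylbut-2-en-1-yl)phenyl]methanone | COCOc1c(C(=O)c2ccc(O)cc2)c(OCOC)c(CC=C(C)C)c(OC)c1CC=C(C)C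
F5 | step 2 | methyl 4-(1-hydroxyethyl)-7-methyl-2-(3-methylbut-2-en-1-yl)-3-oxooct-6-enoate (mixture of diastereomers) | COC(=O)C(CC=C(C)C)C(=O)C(CC=C(C)C)C(C)O
F6 | step 3 | 6-methyl-3,5-bis(3-methylbut-2-en-1-yl)-2-oxo-2H-pyran-4-yl 4-methylbenzenesulfonate | CC1=C(CC=C(C)C)C(OS(=O)(=O)c2ccc(C)cc2)=C(CC=C(C)C)C(=O)O1
F7 | step 1 | methyl 5-methylhex-4-enoate | COC(=O)CCC=C(C)C
A1 | alternative 1 | phloroglucinol (benzene-1,3,5-triol) | Oc1cc(O)cc(O)c1
A2 | alternative 1 | (4-hydroxyphenyl)(2,4,6-trihydroxyphenyl)methanone | O=C(c1ccc(O)cc1)c1c(O)cc(O)cc1O
A3 | alternative 1 | (4-hydroxyphenyl)[2,4,6-trihydroxy-3,5-bis(3-methylbut-2-en-1-yl)phenyl]methanone | O=C(c1ccc(O)cc1)c1c(O)c(CC=C(C)C)c(O)c(CC=C(C)C)c1O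
A4 | alternative 2 | 3-methoxy-2,4-bis(3-methylbut-2-en-1-yl)cyclobut-2-en-1-one (racemic) | COC1=C(CC=C(C)C)C(=O)C1CC=C(C)C
A5 | alternative 2 | 1-{4-[(tert-butyldimethylsilyl)oxy]phenyl}-3-[(triisopropylsilyl)oxy]prop-2-yn-1-one | CC(C)[Si](C(C)C)(C(C)C)OC#CC(=O)c1ccc(O[Si](C)(C)C(C)(C)C)cc1
A6 | alternative 2 | {4-[(tert-butyldimethylsilyl)oxy]phenyl}{2-hydroxy-4-methoxy-3,5-bis(3-methylbut-2-en-1-yl)-6-[(triisopropylsilyl)oxy]phenyl}methanone | COc1c(CC=C(C)C)c(O)c(C(=O)c2ccc(O[Si](C)(C)C(C)(C)C)cc2)c(O[Si](C(C)C)(C(C)C)C(C)C)c1CC=C(C)C
A7 | alternative 3 | dimethyl 3-methoxy-2,4-bis(3-methylbut-2-en-1-yl)pent-2-enedioate (racemic, alkene geometry left open) | COC(=O)C(CC=C(C)C)=C(OC)C(CC=C(C)C)C(=O)OC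
A8 | alternative 3 | 1-{4-[(tert-butyldimethylsilyl)oxy]phenyl}ethan-1-one | CC(=O)c1ccc(O[Si](C)(C)C(C)(C)C)cc1
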